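**Retrosynthesis**
1. The C7 carbinol comes from Noyori transfer hydrogenation of an aryl ketone. That ketone and the C9'-CH2OH both come from opening a γ-lactone (ring B) with a guaiacyl organolithium.
2. The catechol-bearing C7' centre comes from Friedel–Crafts C-arylation of a lactol acetate on the convex face of a cis-fused bicyclic lactone. This puts the aryl trans to both cis side chains.
3. That bicycle comes from mono-DIBAL reduction of the C2-symmetric cis-bislactone (R,R)-**5**. Its two lactones are equivalent, so no regiochemical differentiation is needed. Ring A is the THF, and ring B is opened later.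
4. **5** comes from hydrogenolysis and double lactonisation of the bis-imide **4**. **4** is made by oxidative homocoupling of two molecules of an Evans imide enolate, which forms the C8–C8' bond and both stereocentres in one step.

**Assumption:** the stereocentres are those of the given SMILES (7R,8R,7'S,8'R). The Evans enolate is assumed to couple on the face anti to its benzyl group, so the (R)-auxiliary gives the (R,R)-dimer; if the opposite sense is found, the (S)-auxiliary is used.

---

**Step 1**
Reactants: **1** (R)-4-benzyloxazolidin-2-one; **2** 3-(benzyloxy)propanoic acid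
Product: **3** (R)-4-benzyl-3-[3-(benzyloxy)propanoyl]oxazolidin-2-one
Conditions: **2**, PivCl, Et3N, THF, 0 °C; then **1**, LiCl, rt
Reagents that add atoms: none (PivCl and Et3N only activate the acid)
Why: Mixed-anhydride N-acylation attaches the chiral auxiliary that will control the C8–C8' coupling.

**Step 2**
Reactants: **3** (first molecule, as its lithium Z-enolate) and **3** (second molecule, as its lithium Z-enolate). Two molecules of (R)-4-benzyl-3-[3-(benzyloxy)propanoyl]oxazolidin-2-one (2 equiv) are consumed per molecule of product.
Product: **4** (2R,3R)-1,4-bis[(R)-4-benzyl-2-oxooxazolidin-3-yl]-2,3-bis(benzyloxymethyl)butane-1,4-dione (formula of **4** = 2 × **3** − 2 H)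
Conditions: LiHMDS (2.05 equiv per 2 equiv of **3**), THF, –78 °C; then Cu(II) 2-ethylhexanoate (2.2 equiv), –78 °C → rt
Reagents that add atoms: none (Cu(II) is only a one-electron oxidant, and the two units of **3** are joined by a new C–C bond with loss of two H)
Why: Proposed new method: Cu(II) oxidises the chelated Z-enolates to α-carbonyl radicals or Cu-bound enolates, and the second partner couples anti to the benzyl group to give the C2-symmetric (R,R) dimer, forming C8–C8' and both stereocentres at once. The closest known reaction is the oxidative dimerisation of chiral imide enolates to 2,3-dialkylsuccinates; a mild, non-basic Cu(II) oxidant at low temperature is chosen to limit E1cB loss of BnO⁻.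

**Step 3**
Reactants: **4**
Product: **5** (3aR,6aR)-dihydrofuro[3,4-c]furan-1,4(3H,6H)-dione (C2-symmetric cis-bislactone); auxiliary **1** is recovered
Conditions: H2 (1 atm), 10% Pd/C, EtOAc/MeOH, rt; then TsOH·H2O (10 mol%), toluene, 60 °C
Reagents that add atoms: none
Why: Benzyl hydrogenolysis frees the two primary alcohols, and each then attacks the imide carbonyl on the neighbouring carbon (5-exo acyl substitution, intramolecular transacylation) and releases the auxiliary. Only the threo (R,R) dimer can close to the cis-fused bicycle (the meso dimer would need a trans-fused diquinane), and the stereocentres are untouched.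

**Step 4**
Reactants: **5**
Product: **6** (3aR,6aR)-4-acetoxy-hexahydrofuro[3,4-c]furan-1-one, i.e. the ring-A lactol acetate (anomeric mixture at C4 = C7')
Conditions: DIBAL-H (1.0 equiv), CH2Cl2, –78 °C; then Ac2O, DMAP, pyridine, –78 → 0 °C
Reagents that add atoms: acetic anhydride, CC(=O)OC(C)=O
Why: By C2 symmetry either lactone gives the same mono-lactol, so DIBAL mono-reduction needs no regiocontrol. Trapping as the acetate gives a stable oxocarbenium precursor, and the anomeric configuration is irrelevant because it is destroyed in step 6.

**Step 5**
Reactants: **7** catechol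
Product: **8** 1,2-bis(allyloxy)benzene
Conditions: allyl bromide (2.5 equiv), K2CO3, acetone, reflux
Reagents that add atoms: allyl bromide, C=CCBr (two allyl groups are transferred per catechol)
Why: Double Williamson etherification gives an electron-rich arene nucleophile whose allyl groups can be removed later under neutral Pd(0) conditions.

**Step 6**
Reactants: **6**; **8**
Product: **9** (3aR,4S,6aR)-4-[3,4-bis(allyloxy)phenyl]hexahydrofuro[3,4-c]furan-1-one, cis-fused, with the aryl on the convex face
Conditions: TMSOTf (20 mol%), CH2Cl2, –40 → –10 °C
Reagents that add atoms: none (**8** is the nucleophile and AcOH is lost)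
Why: Proposed new method: TMSOTf ionises the acetate to a bicyclic oxocarbenium, the fused lactone (ring B) blocks the concave face, and the arene attacks the convex face para to one allyloxy group (Friedel–Crafts C-arylation, as in C-aryl glycosidation). This sets Ar' (C7') trans to both C7 and C9', and the bicycle locks C8 and C8' against epimerisation.

**Step 7**
Reactants: **10** 4-bromo-2-methoxyphenol
Product: **11** tert-butyl(4-bromo-2-methoxyphenoxy)dimethylsilane
Conditions: TBSCl, imidazole, DMF, rt
Reagents that add atoms: TBSCl, CC(C)(C)[Si](C)(C)Cl
Why: Silyl protection of the phenol allows clean Li–Br exchange in the next step.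

**Step 8**
Reactants: **9**; **11**
Product: **12** the (4-TBSO-3-methoxyphenyl) ketone on the 2-[3,4-bis(allyloxy)phenyl]-3-(hydroxymethyl)THF (open hydroxy-ketone)
Conditions: **11**, t-BuLi (2.05 equiv), THF, –78 °C, 20 min; add **9**, –78 °C, 1 h; aq. NH4Cl
Reagents that add atoms: none (the aryl group comes from **11**; Br is lost)
Why: Aryllithium addition to the ring-B lactone gives a lactolate that is stable at –78 °C, and on work-up it opens to the aryl ketone (C7) and the free C9'-CH2OH, while ring A and the C8, C8', C7' centres are unchanged.

**Step 9**
Reactants: **12**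
Product: **13** the (7R)-carbinol, with allyl and TBS protecting groups still on
Conditions: RuCl[(R,R)-TsDPEN](p-cymene) (2 mol%), HCO2H/Et3N (5:2), CH2Cl2, 30 °C
Reagents that add atoms: none (formate is only the hydride source)
Why: Noyori asymmetric transfer hydrogenation sets C7 by catalyst control, since the (R,R) catalyst gives the (R)-alcohol for Ar–CO–CHR2 (Ar outranks CHR2), and the mildly acidic formate medium should not epimerise C8.

**Step 10**
Reactants: **13**
Product: **14** the target
Conditions: Pd(PPh3)4 (5 mol%), K2CO3, MeOH, rt, degassed
Reagents that add atoms: none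
Why: Pd(0)/π-allyl transfer to methoxide removes both aryl allyl ethers, and K2CO3/MeOH cleaves the phenolic TBS ether; no stereocentre is α to a carbonyl at this stage, so none is disturbed.

---

**Compound list**
1 | (R)-4-benzyloxazolidin-2-one | O=C1OC[C@@H](Cc2ccccc2)N1 | starting material
2 | 3-(benzyloxy)propanoic acid | OC(=O)CCOCc1ccccc1 | starting material
3 | (R)-4-benzyl-3-[3-(benzyloxy)propanoyl]oxazolidin-2-one | O=C(CCOCc1ccccc1)N1[C@H](Cc2ccccc2)COC1=O | intermediate
4 | (2R,3R)-bis-imide dimer | O=C(N1[C@H](Cc2ccccc2)COC1=O)[C@@H](COCc1ccccc1)[C@H](COCc1ccccc1)C(=O)N1[C@H](Cc2ccccc2)COC1=O | intermediate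
5 | (3aR,6aR)-cis-bislactone | O=C1OC[C@@H]2C(=O)OC[C@H]12 | intermediate
6 | lactol acetate of 5 (anomeric mixture at the acetal carbon) | CC(=O)OC1OC[C@@H]2C(=O)OC[C@H]12 | intermediate
7 | catechol | Oc1ccccc1O | starting material
8 | 1,2-bis(allyloxy)benzene | C=CCOc1ccccc1OCC=C | intermediate
9 | aryl-THF lactone (aryl exo) | C=CCOc1ccc([C@H]2OC[C@@H]3C(=O)OC[C@H]23)cc1OCC=C | intermediate
10 | 4-bromo-2-methoxyphenol | COc1cc(Br)ccc1O | starting material
11 | TBS ether of 10 | COc1cc(Br)ccc1O[Si](C)(C)C(C)(C)C | intermediate
12 | hydroxy-ketone | COc1cc(C(=O)[C@H]2CO[C@H](c3ccc(OCC=C)c(OCC=C)c3)[C@H]2CO)ccc1O[Si](C)(C)C(C)(C)C | intermediate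
13 | protected (7R)-alcohol | COc1cc([C@H](O)[C@H]2CO[C@H](c3ccc(OCC=C)c(OCC=C)c3)[C@H]2CO)ccc1O[Si](C)(C)C(C)(C)C | intermediate
14 | target | COc1cc([C@H](O)[C@H]2CO[C@H](c3ccc(O)c(O)c3)[C@H]2CO)ccc1O | target

**Total steps:** 10 (steps 5 and 7 are parallel preparations of the two aryl partners).
**Longest linear sequence:** 8 steps (1 → 2 → 3 → 4 → 6 → 8 → 9 → 10, counting step 2 as one step).

**Three steps most likely to fail**
1. **Step 2 (oxidative dimerisation).** The β-benzyloxy enolate may eliminate BnO⁻, or the coupling may give poor dl/meso or facial selectivity.
   - Fallback: drop the auxiliary and make racemic threo material instead. Couple methyl 3-(benzyloxy)propanoate (LDA, then CuCl2 or I2) to give a dl/meso diester mixture and separate the dl diester. Hydrolyse it (LiOH, THF/H2O, 0 °C) and resolve the diacid by crystallisation of its salt with a chiral amine, such as (R)-1-phenylethylamine. Then hydrogenolyse and lactonise (H2, Pd/C; TsOH) to give (R,R)-**5**. This gives up the auxiliary-controlled asymmetric coupling and halves the maximum yield.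
2. **Step 6 (Friedel–Crafts C-arylation).** Facial selectivity may be eroded, or the cation may eliminate to an enol ether.
   - Fallback: add 3,4-bis(allyloxy)phenyllithium (from the aryl bromide) to one lactone of **5** to give the aryl lactol. Reduce it with Et3SiH/BF3·OEt2, which gives the kinetic cis-aryl product by hydride delivery to the convex face. Then epimerise the benzylic ether with Lewis acid (via the benzylic cation) to the thermodynamic exo (trans) isomer **9**.
3. **Step 8 (aryllithium addition).** Risks are over-addition, E1cB ring-opening of the β-alkoxy lactone enolate, and epimerisation at C8.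
   - Fallback: open the lactone with MeONHMe·AlMe3 to the hydroxy Weinreb amide and protect the C9' alcohol as its TBS ether. Add the Grignard reagent from **11** (ArMgBr) to give the ketone, then carry on with the transfer hydrogenation and Pd(0)/K2CO3/MeOH deprotection, adding a final TBAF step to remove the primary TBS ether.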